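**Retrosynthetic overview**
1. Target 7 ⇒ alcohol 6 by disconnecting the benzylic C–O–SO3H bond (late O-sulfation of the primary alcohol in preference to the hindered phenol).
2. 6 ⇒ aldehyde 5 by functional-group interconversion (CHO reduction); the CHO is kept until the aryl sulfate is in place because it makes the para-OH the most acidic hydroxyl.
3. 5 ⇒ 4 by regioselective sulfation of the 4-OH monophenoxide (para to CHO).
4. 4 ⇒ 1 by exhaustive ring bromination of commercial 3,4-dihydroxybenzaldehyde.
5. No ring is formed (the benzene ring is bought) and the target has no stereocentre.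

Assumption: the target is achiral, so "single enantiomer" does not apply. Sulfate monoesters are drawn as free acids, as in the target SMILES, but are carried as triethylammonium or sodium salts; the free diacid is released only at the end on cold H+ resin.

The route is designed from general reactivity principles and has not been run. Steps 2 and 4 rest on selectivity arguments rather than on a known procedure for this substrate.

**Step 1**
Reactants: 1 3,4-dihydroxybenzaldehyde
Product: 4 2,3,6-tribromo-4,5-dihydroxybenzaldehyde, via 3-bromo-4,5-dihydroxybenzaldehyde 2 (not isolated), via 2,3-dibromo-4,5-dihydroxybenzaldehyde 3 (not isolated)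
Conditions: Br2 (3.5 eq), Fe powder (5 mol%), AcOH, rt → 70 °C; aq. NaHSO3 quench, precipitate from water
Reagents that add atoms: bromine, BrBr
Why: Electrophilic aromatic bromination: the two phenolic OH groups activate all three free ring positions (ortho to 4-OH, then para and ortho to 3-OH), so excess Br2/FeBr3 in anhydrous AcOH fills them in turn while the CHO survives; no stereocentre is formed.

**Step 2**
Reactants: 4 2,3,6-tribromo-4,5-dihydroxybenzaldehyde
Product: 5 2,3,5-tribromo-4-formyl-6-hydroxyphenyl hydrogen sulfate (OSO3H para to CHO, free OH meta to CHO)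
Conditions: Et3N (1.05 eq), SO3·NMe3 (1.2 eq), DMF, rt → 40 °C; C18 (H2O/MeCN), isolated as the Et3NH+ salt
Reagents that add atoms: sulfur trioxide–trimethylamine complex, C[N+](C)(C)S(=O)(=O)[O-]
Why: O-sulfation by sulfuryl transfer from an amine–SO3 complex: one equivalent of base ionises only the 4-OH (a vinylogous acid para to CHO, the most acidic hydroxyl), and only that phenoxide attacks the mild SO3·NMe3, the same acidity-ordered selectivity that allows 4-O-monoalkylation of protocatechualdehyde.

**Step 3**
Reactants: 5 2,3,5-tribromo-4-formyl-6-hydroxyphenyl hydrogen sulfate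
Product: 6 2,3,5-tribromo-6-hydroxy-4-(hydroxymethyl)phenyl hydrogen sulfate
Conditions: NaBH4 (1.0 eq), THF/H2O 4:1, 0 °C, 30 min; neutralise, C18 desalting
Reagents that add atoms: none
Why: Borohydride reduction (1,2-hydride addition) of the aldehyde to the primary alcohol; aryl sulfate anions, aryl bromides and the phenol are inert to NaBH4, and the new CH2OH carbon is not a stereocentre.

**Step 4**
Reactants: 6 2,3,5-tribromo-6-hydroxy-4-(hydroxymethyl)phenyl hydrogen sulfate
Product: 7 2,3,5-tribromo-6-hydroxy-4-[(sulfooxy)methyl]phenyl hydrogen sulfate (target)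
Conditions: SO3·pyridine (1.5 eq), DMF, 0 °C, 2 h; aq. NaHCO3 to pH 7, C18 (disodium salt); Dowex 50W-X8 (H+), H2O, 0 °C, freeze-dry (no alcohols, no heat)
Reagents that add atoms: sulfur trioxide–pyridine complex, O=S(=O)([O-])[n+]1ccccc1
Why: Chemoselective O-sulfation with SO3·pyridine in base-free DMF: the primary benzylic alcohol reacts faster than the remaining phenol, which stays protonated (pyridine is too weak a base) and is flanked by Br and the anionic sulfate; no stereocentre is involved.

**Compound list**
1 | 3,4-dihydroxybenzaldehyde (protocatechualdehyde) | O=Cc1ccc(O)c(O)c1 | starting material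
2 | 3-bromo-4,5-dihydroxybenzaldehyde | O=Cc1cc(O)c(O)c(Br)c1 | intermediate (not isolated)
3 | 2,3-dibromo-4,5-dihydroxybenzaldehyde | O=Cc1cc(O)c(O)c(Br)c1Br | intermediate (not isolated)
4 | 2,3,6-tribromo-4,5-dihydroxybenzaldehyde | O=Cc1c(Br)c(O)c(O)c(Br)c1Br | intermediate
5 | 2,3,5-tribromo-4-formyl-6-hydroxyphenyl hydrogen sulfate | O=Cc1c(Br)c(O)c(OS(=O)(=O)O)c(Br)c1Br | intermediate
6 | 2,3,5-tribromo-6-hydroxy-4-(hydroxymethyl)phenyl hydrogen sulfate | OCc1c(Br)c(O)c(OS(=O)(=O)O)c(Br)c1Br | intermediate
7 | 2,3,5-tribromo-6-hydroxy-4-[(sulfooxy)methyl]phenyl hydrogen sulfate (achiral) | O=S(=O)(O)OCc1c(Br)c(O)c(OS(=O)(=O)O)c(Br)c1Br | target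

**Total step count:** 4. **Longest linear sequence:** 4 steps (1 → 4 → 5 → 6 → 7).

**Three steps most likely to fail, with fallbacks**

Step 2 (regioselective mono-sulfation; risk of the 5-O-sulfate isomer, disulfate, or an inseparable salt mixture). The fallback sets out from 4 and comes back at 5, and uses a protecting group placed on the other oxygen through the dianion. Compound 4 is converted into its dianion (NaH 2.1 eq, THF/DMF, 0 °C) and treated with TIPSCl (1.0 eq). Silylation occurs on the more nucleophilic, less stabilised 5-phenoxide, and any 4-O-silyl isomer equilibrates to the same more stable 4-phenoxide. This gives 2,3,6-tribromo-4-hydroxy-5-[(triisopropylsilyl)oxy]benzaldehyde F6, a neutral compound that can be chromatographed and whose regiochemistry can be checked by HMBC from the CHO and OH protons. Its only free hydroxyl is then sulfated (SO3·pyridine, pyridine, rt) to 2,3,5-tribromo-4-formyl-6-[(triisopropylsilyl)oxy]phenyl hydrogen sulfate F7. TBAF in THF at 0 °C removes the silyl group and gives 5.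

Step 4 (alcohol-versus-phenol selectivity; risk of trisulfate, and the benzylic sulfate is solvolysis-prone). The fallback sets out from 6 and comes back at 7, and masks the phenol before sulfation. Phenoxide-selective acetylation of 6 in water (Ac2O, aq. NaHCO3/THF, 0 °C; the benzylic alcohol is not acylated under these conditions) gives 2-(acetyloxy)-3,5,6-tribromo-4-(hydroxymethyl)phenyl hydrogen sulfate F8. Excess SO3·pyridine in DMF can then only sulfate the alcohol, giving 2-(acetyloxy)-3,5,6-tribromo-4-[(sulfooxy)methyl]phenyl hydrogen sulfate F9. Cold aqueous NH3 cleaves the electron-poor aryl acetate without touching either sulfate and gives 7 after the same cold H+ resin treatment.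

Step 1 (third bromination may stall next to the CHO; catechol oxidation or bromodeformylation may compete). The fallback sets out from 1 and comes back at 4, and brominates a ring that carries no formyl group. Compound 1 is hydrogenolysed (H2, Pd/C, AcOH, cat. HCl) to 4-methylcatechol F1, which can equally be bought. Br2 (3.1 eq) in AcOH gives 3,4,6-tribromo-5-methylbenzene-1,2-diol F2. Ac2O/pyridine gives 3,4,6-tribromo-5-methyl-1,2-phenylene diacetate F3. Wohl–Ziegler bromination (NBS, AIBN, PhCF3, reflux) gives 3,4,6-tribromo-5-(bromomethyl)-1,2-phenylene diacetate F4. Kornblum oxidation (DMSO, NaHCO3, 90 °C) gives 3,4,6-tribromo-5-formyl-1,2-phenylene diacetate F5. Catalytic K2CO3 in MeOH then removes both acetates and gives 4.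

**Further compounds**
F1 | step 1 | 4-methylcatechol (4-methylbenzene-1,2-diol) | Cc1ccc(O)c(O)c1
F2 | step 1 | 3,4,6-tribromo-5-methylbenzene-1,2-diol | Cc1c(Br)c(O)c(O)c(Br)c1Br
F3 | step 1 | 3,4,6-tribromo-5-methyl-1,2-phenylene diacetate | Cc1c(Br)c(OC(C)=O)c(OC(C)=O)c(Br)c1Br
F4 | step 1 | 3,4,6-tribromo-5-(bromomethyl)-1,2-phenylene diacetate | BrCc1c(Br)c(OC(C)=O)c(OC(C)=O)c(Br)c1Br
F5 | step 1 | 3,4,6-tribromo-5-formyl-1,2-phenylene diacetate | O=Cc1c(Br)c(OC(C)=O)c(OC(C)=O)c(Br)c1Br
F6 | step 2 | 2,3,6-tribromo-4-hydroxy-5-[(triisopropylsilyl)oxy]benzaldehyde | O=Cc1c(Br)c(O[Si](C(C)C)(C(C)C)C(C)C)c(O)c(Br)c1Br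
F7 | step 2 | 2,3,5-tribromo-4-formyl-6-[(triisopropylsilyl)oxy]phenyl hydrogen sulfate | O=Cc1c(Br)c(O[Si](C(C)C)(C(C)C)C(C)C)c(OS(=O)(=O)O)c(Br)c1Br
F8 | step 4 | 2-(acetyloxy)-3,5,6-tribromo-4-(hydroxymethyl)phenyl hydrogen sulfate | OCc1c(Br)c(OC(C)=O)c(OS(=O)(=O)O)c(Br)c1Br
F9 | step 4 | 2-(acetyloxy)-3,5,6-tribromo-4-[(sulfooxy)methyl]phenyl hydrogen sulfate | O=S(=O)(O)OCc1c(Br)c(OC(C)=O)c(OS(=O)(=O)O)c(Br)c1Br
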